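All runs were generated by integration with made-up constants; scatter was added.

**Leftovers first.** The south-east run ends at 20.0 h with 19.5% left-handed substrate and 47.1% right-handed substrate. Each was charged as half of the total, so the fractions left are 39.0% and 94.2%.

| setting | south | east | south-east | flask |
|---|---|---|---|---|
| left-handed substrate | 0.050 M | 0.050 M | 0.050 M | 0.050 M |
| right-handed substrate | 0.050 M | 0.050 M | 0.050 M | 0.050 M |
| partner | 0.020 M | 0.030 M | 0.040 M | 0.0400 M |
| precatalyst | 0.32 mM | 0.32 mM | 0.48 mM | 0.32 mM |
| remark | run made earlier | run made earlier | run made earlier |  |
| time |  |  |  | 20 h |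

- south (time / h: left-handed substrate / %, right-handed substrate / %, left-handed product / %): 2.50: 46.7, 50.2, 3.2; 8.00: 40.8, 49.8, 9.5; 12.0: 38.0, 49.8, 12.2; 20.0: 35.5, 49.0, 14.9
- east (time / h: left-handed substrate / %, right-handed substrate / %, left-handed product / %): 5.00: 39.9, 49.2, 9.6; 10.0: 34.2, 48.6, 15.7; 15.0: 30.8, 48.3, 19.3; 20.0: 28.6, 47.6, 21.6
- south-east (time / h: left-handed substrate / %, right-handed substrate / %, left-handed product / %): 5.00: 33.5, 48.6, 16.5; 10.0: 25.4, 47.9, 24.5; 15.0: 21.4, 47.6, 28.6; 20.0: 19.5, 47.1, 30.8

(readings scatter by 0.3 percentage points)

- catalyst is single-handed; left-handed substrate and right-handed substrate are mirror images of each other, charged as a racemate, each of them at the stated concentration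
- an excess is the difference of the two amounts in percent of their sum
- an excess is below zero if the other one leads

**Two clocks.** Both substrates meet the same partner and catalyst, so I give each fraction left an exponential with its own time constant; as c(partner) falls, both stretch alike. Averaged over the south-east run they are 21.2 h and 335 h. Their ratio 15.8 is the selectivity factor, ln(fraction of left-handed substrate left) over ln(fraction of right-handed substrate left). It is a reading: 0.3 percentage points of scatter sits on a right-handed loss of 2.9 points.

**My reckoning.** The flask has the south-east charges except precatalyst, 0.32 mM against 0.48 mM. I take the pace as proportional to catalyst, so its 20 h matches 13.3 h of south-east. Interpolating on a log scale between the readings at 10.0 h and 15.0 h gives 22.7% left-handed substrate, a fraction 45.3%. The factor then leaves a right-handed fraction 95.1%. So I expect c 29.8%, eP 83.6% and eS 35.5%.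

* part of the left-handed substrate and right-handed substrate charged together that has reacted at 20 h
* excess of left-handed product over right-handed product in the product at 20 h
* excess of right-handed substrate over left-handed substrate among what is left of the two at 20 h

**The forecast.** It gives c 29.8% (28.3% to 31.3%), eP 82.5% (80% to 85%) and eS 35% (32.5% to 37.5%). It scales time as I do: “The flask matches south-east in everything except catalyst, so 20 h here equals about 13.3 h of south-east”. Its selectivity factor is about 14.5, and mine is 15.8.

**The result.** The flask gives c 29.9%, eP 83.6% and eS 35.7%, inside the forecast's ranges.

    partner + catalyst + left-handed substrate → catalyst + left-handed product (k = 1.81 L² mol⁻² s⁻¹)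
    partner + catalyst + right-handed substrate → catalyst + right-handed product (k = 0.114 L² mol⁻² s⁻¹)
    partner + precatalyst → catalyst + spent reagent (k = 0.0152 L mol⁻¹ s⁻¹)

**Same factor again.** The flask keeps 45% of its left-handed substrate, and my factor turns that into 95.1% of the right-handed charge; the flask holds 95%. Precatalyst is down to 1.71% at 2.00 h, and its delay makes no difference to c. The neighbouring flask with 0.16 M of partner keeps 0.97% of its left-handed substrate. The factor gives 74.6% of the right-handed charge, and that flask holds 75%, with eS 97.4% and eP 59.3%.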